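The C1–C10 oxirane of the ten-membered carbocycle is traced back to an E-configured trisubstituted C1=C10 alkene, and that alkene to an eleven-membered cyclic sulfone in which sulfur sits between C1 and C10. One Ramberg–Bäcklund operation halogenates an α-carbon, joins C1 to C10 through a transient thiirane dioxide and expels SO2, so ring contraction and alkene formation happen together. The sulfone already carries the (4R,5R)-oxirane and the C6, C7 and C8 oxygens (TBS, PMB and DMB ethers, all removable without acid). It is assembled from 2-deoxy-D-ribose (C6–C10) and 5-chloropent-1-yne (C1–C5) by chromium-mediated coupling and a thiolate ring closure at C1.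

Key step: step 14

Remark: locants are those of the germacrane skeleton of the target (ring C1–C10, C14 on C10, C15 on C4, lactone carbons C11–C13); PMB = 4-methoxybenzyl, DMB = 3,4-dimethoxybenzyl, TBS = tert-butyldimethylsilyl; 13–19 are carried as both C10 epimers and 31–33 as both C11 epimers, which is assumed harmless because C10 and C11 become sp2 in steps 14 and 25.

Step 1
Reactants: 1 2-deoxy-D-ribose
Product: 2 (2R,3S)-hex-5-ene-1,2,3-triol
Conditions: Ph3PCH3Br, KOtBu, THF, 0 °C to reflux
Reagents that add atoms: methyltriphenylphosphonium bromide, C[P+](c1ccccc1)(c1ccccc1)c1ccccc1.[Br-]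
Why: Wittig methylenation of the open-chain aldehyde form of the lactol (excess ylide tolerates the free hydroxyls) turns C10 into a vinyl group without touching the C7 and C8 stereocentres taken from the sugar.

Step 2
Reactants: 2 (2R,3S)-hex-5-ene-1,2,3-triol
Product: 3 (2R,4S,5R)-2-(3,4-dimethoxyphenyl)-4-(prop-2-enyl)-1,3-dioxan-5-ol
Conditions: 3,4-(MeO)2C6H3CH(OMe)2, CSA (cat.), CH2Cl2, rt
Reagents that add atoms: 3,4-dimethoxybenzaldehyde dimethyl acetal, COC(OC)c1ccc(OC)c(OC)c1
Why: Acid-catalysed transacetalisation under thermodynamic control should select the six-membered 1,3-dioxane across the C6 and C8 oxygens, the only acetal in which aryl, allyl and hydroxyl groups are all equatorial, leaving C7–OH free; the acetal carbon is set by the equatorial preference of the aryl group.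

Step 3
Reactants: 3 (2R,4S,5R)-2-(3,4-dimethoxyphenyl)-4-(prop-2-enyl)-1,3-dioxan-5-ol
Product: 4 (2R,4S,5R)-2-(3,4-dimethoxyphenyl)-5-(4-methoxybenzyloxy)-4-(prop-2-enyl)-1,3-dioxane
Conditions: NaH, PMBCl, Bu4NI (cat.), DMF, 0 °C to rt
Reagents that add atoms: 4-methoxybenzyl chloride, COc1ccc(CCl)cc1
Why: Williamson etherification of the only free hydroxyl installs at C7 an ether that cannot migrate to a neighbouring oxygen and is later removed oxidatively.

Step 4
Reactants: 4 (2R,4S,5R)-2-(3,4-dimethoxyphenyl)-5-(4-methoxybenzyloxy)-4-(prop-2-enyl)-1,3-dioxane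
Product: 5 (2R,3S)-3-(3,4-dimethoxybenzyloxy)-2-(4-methoxybenzyloxy)hex-5-en-1-ol
Conditions: iBu2AlH, toluene, −40 to 0 °C
Reagents that add atoms: none
Why: Regioselective reductive opening of the arylidene acetal: iBu2AlH coordinates the less hindered primary-side oxygen and delivers hydride to the resulting oxocarbenium ion, which leaves the DMB ether on the secondary C8 oxygen and frees the primary C6 hydroxyl.

Step 5
Reactants: 5 (2R,3S)-3-(3,4-dimethoxybenzyloxy)-2-(4-methoxybenzyloxy)hex-5-en-1-ol
Product: 6 (2S,3S)-3-(3,4-dimethoxybenzyloxy)-2-(4-methoxybenzyloxy)hex-5-enal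
Conditions: Dess–Martin periodinane, NaHCO3, CH2Cl2, 0 °C to rt
Reagents that add atoms: none
Why: Buffered Dess–Martin oxidation gives the α-alkoxy aldehyde under non-basic conditions, so C7 should not epimerise.

Step 6
Reactants: 7 5-chloropent-1-yne
Product: 9 (E)-5-chloro-1-iodo-2-methylpent-1-ene, via alkenyldimethylalane 8 (not isolated)
Conditions: AlMe3, (C5H5)2ZrCl2 (cat.), CH2Cl2, 0 °C to rt; then I2, THF, −30 °C
Reagents that add atoms: trimethylaluminium, C[Al](C)C; iodine, II
Why: (C5H5)2ZrCl2-catalysed syn-carboalumination puts methyl on the internal carbon and aluminium on the terminus, and iodinolysis with retention gives the E-alkenyl iodide that fixes the later C4=C5 geometry, the primary chloride being inert to the alane.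

Step 7
Reactants: 6 (2S,3S)-3-(3,4-dimethoxybenzyloxy)-2-(4-methoxybenzyloxy)hex-5-enal; 9 (E)-5-chloro-1-iodo-2-methylpent-1-ene
Product: 10 open-chain C6 allylic alcohol (4E; 6R,7R,8S; C1–Cl; C7–OPMB; C8–ODMB; C10=C14 vinyl)
Conditions: CrCl2, NiCl2 (cat.), DMSO, rt
Reagents that add atoms: none
Why: Nozaki–Hiyama–Kishi coupling (NiCl2-catalysed formation of the alkenylchromium species from CrCl2, selective for the aldehyde and inert to the alkyl chloride) forms C5–C6 with retention of alkene geometry, and Felkin–Anh addition anti to the C7 alkoxy group, reinforced by the anti-disposed C8 alkoxy group, should set C6 as the 6,7-anti alcohol.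

Step 8
Reactants: 10 open-chain C6 allylic alcohol
Product: 11 epoxy alcohol (4R,5R,6S,7R,8S; 4,5-oxirane; C6–OH)
Conditions: mCPBA, NaHCO3, CH2Cl2, −20 to 0 °C
Reagents that add atoms: 3-chloroperoxybenzoic acid, O=C(OO)c1cccc(Cl)c1
Why: Hydroxyl-assisted peracid epoxidation of the allylic alcohol, in which allylic 1,3-strain between the C6 substituents and the cis methyl on C4 fixes the reactive conformer so that oxygen arrives syn to the hydroxyl, should give the threo (4R,5R)-oxirane from the 6,7-anti alcohol, while the monosubstituted C10=C14 alkene is far less nucleophilic.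

Step 9
Reactants: 11 epoxy alcohol
Product: 12 C6 TBS ether (4R,5R,6S,7S,8S)
Conditions: TBSOTf, 2,6-lutidine, CH2Cl2, −78 °C
Reagents that add atoms: tert-butyldimethylsilyl trifluoromethanesulfonate, CC(C)(C)[Si](C)(C)OS(=O)(=O)C(F)(F)F
Why: Silylation with the triflate and a hindered pyridine base at low temperature caps C6–OH without forming a free alkoxide, so Payne rearrangement of the epoxy alcohol is avoided.

Step 10
Reactants: 12 C6 TBS ether
Product: 13 C10 secondary alcohol (C10–OH with C14 methyl; both C10 epimers)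
Conditions: Co(acac)2 (cat.), PhSiH3, O2 (1 atm), THF, rt
Reagents that add atoms: dioxygen, O=O
Why: Mukaiyama hydration (hydrogen-atom transfer to the terminal alkene from the hydride generated from Co(acac)2 and PhSiH3, then trapping of the secondary C10 radical by O2) gives the Markovnikov alcohol at the only alkene left under neutral conditions, and either C10 configuration is acceptable.

Step 11
Reactants: 13 C10 secondary alcohol
Product: 14 C10 thioacetate (both C10 epimers)
Conditions: PPh3, DIAD, AcSH, THF, 0 °C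
Reagents that add atoms: thioacetic acid, CC(=O)S
Why: Mitsunobu displacement with thioacetic acid forms the secondary C10–S bond intermolecularly with inversion, so that the later ring closure can take place at the primary carbon, and the chloride and the oxirane are inert to the weakly nucleophilic thioacetate.

Step 12
Reactants: 14 C10 thioacetate
Product: 16 eleven-membered cyclic sulfide (S between C1 and C10; 4,5-oxirane; C6–OTBS; C7–OPMB; C8–ODMB), via cesium thiolate 15 (not isolated)
Conditions: Cs2CO3, MeOH, NaI (cat.), degassed DMF, high dilution, 50 °C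
Reagents that add atoms: none
Why: Methanolysis of the thioacetate releases the cesium thiolate, which closes the eleven-membered thiacycle by SN2 at the primary C1 chloride (iodide catalysis, high dilution); with sulfur on C10 the thiolate stays remote from the oxirane, whose nearer carbon C5 is hindered by the quaternary C4 and the silyloxy-bearing C6.

Step 13
Reactants: 16 eleven-membered cyclic sulfide
Product: 17 eleven-membered cyclic sulfone (S between C1 and C10; 4R,5R-oxirane; C6–OTBS; C7–OPMB; C8–ODMB)
Conditions: mCPBA (2.2 equiv), NaHCO3, CH2Cl2, 0 °C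
Reagents that add atoms: 3-chloroperoxybenzoic acid, O=C(OO)c1cccc(Cl)c1
Why: Peracid oxidation of the sulfide through the sulfoxide to the sulfone is much faster than any reaction of the benzyl-type ethers, the silyl ether or the oxirane.

Step 14
Reactants: 17 eleven-membered cyclic sulfone
Product: 20 ten-membered (E)-1(10)-ene (4R,5R-oxirane; C6–OTBS; C7–OPMB; C8–ODMB), via 1-bromo sulfone 18 (not isolated), via episulfone 19 (not isolated)
Conditions: CBr2F2, KOH/Al2O3, tBuOH/CH2Cl2, 0 °C to rt
Reagents that add atoms: none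
Why: Base removes an α-proton of the sulfone, the carbanion takes bromine from CBr2F2 (expected at the less hindered C1), and a second deprotonation at C10 is followed by 1,3-displacement of bromide to give the thiirane 1,1-dioxide, which loses SO2 stereospecifically to leave C1=C10. The closest known reaction type is the one-pot halogenative Ramberg–Bäcklund contraction of cyclic sulfones to cycloalkenes one atom smaller. The ten-membered carbocycle arises by contraction of the eleven-membered thiacycle: the C1–C10 bond forms in a 3-exo-tet closure to the bicyclic episulfone, and the carbocycle is left when SO2 is expelled. No stereocentre is created, C10 is destroyed so that both epimers converge, and the only new stereoelement is the alkene geometry. E geometry is needed; C1 is the one epimerisable carbon of the episulfone (C10 is quaternary there), and under excess alkoxide it should equilibrate to the isomer with C2 and C9 trans before extrusion, an arrangement that the trans-4,5-oxirane and the pseudo-equatorial C6 and C8 substituents accommodate in a crown-type ring conformation. The oxirane, the silyl ether and the benzyl-type ethers are stable to KOH in tBuOH, and no leaving group lies β to either sulfonyl carbanion.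

Step 15
Reactants: 20 ten-membered (E)-1(10)-ene
Product: 21 diepoxide (1R,4R,5R,6S,7S,8S,10R; C6–OTBS; C7–OPMB; C8–ODMB)
Conditions: mCPBA, NaHCO3, CH2Cl2, 0 °C
Reagents that add atoms: 3-chloroperoxybenzoic acid, O=C(OO)c1cccc(Cl)c1
Why: Peracid epoxidation of the only alkene, for which only the outer face of an E-alkene in a ten-membered ring is accessible, should give the (1R,10R)-oxirane because the conformer that keeps the C6 and C8 substituents pseudo-equatorial (C14 and C15 on the same side, as in natural germacranolides) exposes that face.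

Step 16
Reactants: 21 diepoxide
Product: 22 C8 alcohol (1R,4R,5R,6S,7S,8S,10R; C6–OTBS; C7–OPMB)
Conditions: DDQ (1.1 equiv), CH2Cl2/pH 7 buffer, 0 °C
Reagents that add atoms: none
Why: Oxidative debenzylation by DDQ is faster for the more electron-rich 3,4-dimethoxybenzyl ether than for the 4-methoxybenzyl ether, so one equivalent in buffered wet CH2Cl2 should free only C8–OH under neutral conditions that spare both oxiranes.

Step 17
Reactants: 22 C8 alcohol; 23 tiglic acid
Product: 25 C8 tiglate (C6–OTBS; C7–OPMB), via mixed anhydride 24 (not isolated)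
Conditions: 2,4,6-Cl3C6H2COCl, Et3N, THF, rt; then 22, DMAP, toluene, rt
Reagents that add atoms: none
Why: Yamaguchi esterification, in which DMAP attacks the less hindered tigloyl carbonyl of the mixed anhydride, acylates the secondary C8 hydroxyl without isomerising the E-configured tigloyl alkene.

Step 18
Reactants: 25 C8 tiglate
Product: 26 C6 alcohol (1R,4R,5R,6S,7R,8S,10R; C7–OPMB; C8–O-tigloyl)
Conditions: HF·pyridine, pyridine, THF, 0 °C to rt
Reagents that add atoms: none
Why: Buffered fluoride cleaves the secondary silyl ether at C6 without generating a free alkoxide beside the oxirane or the ester, so neither Payne rearrangement nor acyl migration is expected.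

Step 19
Reactants: 27 benzyl 2-(diethoxyphosphoryl)acetate
Product: 28 benzyl 2-(diethoxyphosphoryl)-3-hydroxypropanoate (racemic)
Conditions: aq. HCHO (1 equiv), K2CO3 (cat.), THF/H2O, 0 °C
Reagents that add atoms: formaldehyde, C=O
Why: Base-catalysed aldol-type hydroxymethylation of the doubly activated methylene should stop largely at the mono-adduct when one equivalent of formaldehyde and only catalytic weak base are used.

Step 20
Reactants: 28 benzyl 2-(diethoxyphosphoryl)-3-hydroxypropanoate
Product: 29 benzyl 3-(tert-butyldimethylsilyloxy)-2-(diethoxyphosphoryl)propanoate (racemic)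
Conditions: TBSCl, imidazole, DMF, rt
Reagents that add atoms: tert-butyldimethylsilyl chloride, CC(C)(C)[Si](C)(C)Cl
Why: Standard silylation of the primary alcohol under weakly basic conditions protects the future C13 hydroxyl.

Step 21
Reactants: 29 benzyl 3-(tert-butyldimethylsilyloxy)-2-(diethoxyphosphoryl)propanoate
Product: 30 3-(tert-butyldimethylsilyloxy)-2-(diethoxyphosphoryl)propanoic acid (racemic)
Conditions: H2 (1 atm), Pd/C, EtOAc, rt
Reagents that add atoms: none
Why: Hydrogenolysis of the benzyl ester liberates the acid under neutral conditions and avoids hydroxide, which could trigger β-elimination of the silyloxy group.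

Step 22
Reactants: 26 C6 alcohol; 30 3-(tert-butyldimethylsilyloxy)-2-(diethoxyphosphoryl)propanoic acid
Product: 31 C6 phosphonoacetate ester (C7–OPMB; C8–O-tigloyl; C13–OTBS; both C11 epimers)
Conditions: EDC·HCl, DMAP, CH2Cl2, 0 °C to rt
Reagents that add atoms: none
Why: Carbodiimide/DMAP (Steglich) esterification attaches the phosphonoacetate unit that carries the protected C13 hydroxyl to C6–OH under non-basic conditions.

Step 23
Reactants: 31 C6 phosphonoacetate ester
Product: 32 C7 alcohol (C6–O-phosphonoacyl; C8–O-tigloyl; C13–OTBS)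
Conditions: DDQ, CH2Cl2/pH 7 buffer, 0 °C to rt
Reagents that add atoms: none
Why: DDQ oxidation removes the remaining 4-methoxybenzyl ether at C7, the esters, silyl ether, phosphonate and oxiranes being inert and no neighbouring free hydroxyl being present to trap the benzylic cation.

Step 24
Reactants: 32 C7 alcohol
Product: 33 C7 ketone (1R,4R,5R,6R,8S,10R; C6–O-phosphonoacyl; C8–O-tigloyl; C13–OTBS)
Conditions: Dess–Martin periodinane, NaHCO3, CH2Cl2, 0 °C
Reagents that add atoms: none
Why: Buffered Dess–Martin oxidation converts C7–OH into the ketone without base, so the β,γ-epoxy ketone is not exposed to enolising conditions before cyclisation.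

Step 25
Reactants: 33 C7 ketone
Product: 34 13-O-TBS ether of the target (7(11)-en-6,12-olide closed)
Conditions: LiCl, DBU, MeCN, 0 °C
Reagents that add atoms: none
Why: Intramolecular Horner–Wadsworth–Emmons olefination, in which lithium chelation makes the phosphonate the most acidic site so that a mild amidine base forms the carbanion selectively, should close the five-membered ring onto the C7 ketone to give the C7=C11 butenolide faster than enolisation towards C6 or loss of the β-silyloxy group.

Step 26
Reactants: 34 13-O-TBS ether of the target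
Product: 35 CNP0111480.1 (target)
Conditions: HF·pyridine, pyridine, THF, 0 °C
Reagents that add atoms: none
Why: Buffered HF·pyridine removes the primary silyl ether, and the oxiranes, the tiglate and the butenolide should tolerate these near-neutral conditions.

Compound list

1 | 2-deoxy-D-ribose, (3S,4R)-3,4,5-trihydroxypentanal | O=CC[C@H](O)[C@H](O)CO | starting material
2 | (2R,3S)-hex-5-ene-1,2,3-triol | C=CC[C@H](O)[C@H](O)CO | intermediate
3 | (2R,4S,5R)-2-(3,4-dimethoxyphenyl)-4-(prop-2-enyl)-1,3-dioxan-5-ol (acetal across the C6 and C8 oxygens, C7–OH free) | C=CC[C@@H]1O[C@H](c2ccc(OC)c(OC)c2)OC[C@H]1O | intermediate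
4 | (2R,4S,5R)-2-(3,4-dimethoxyphenyl)-5-(4-methoxybenzyloxy)-4-(prop-2-enyl)-1,3-dioxane | C=CC[C@@H]1O[C@H](c2ccc(OC)c(OC)c2)OC[C@H]1OCc1ccc(OC)cc1 | intermediate
5 | (2R,3S)-3-(3,4-dimethoxybenzyloxy)-2-(4-methoxybenzyloxy)hex-5-en-1-ol | C=CC[C@H](OCc1ccc(OC)c(OC)c1)[C@H](OCc1ccc(OC)cc1)CO | intermediate
6 | (2S,3S)-3-(3,4-dimethoxybenzyloxy)-2-(4-methoxybenzyloxy)hex-5-enal | C=CC[C@H](OCc1ccc(OC)c(OC)c1)[C@H](OCc1ccc(OC)cc1)C=O | intermediate
7 | 5-chloropent-1-yne | C#CCCCCl | starting material
8 | [(E)-5-chloro-2-methylpent-1-enyl]dimethylalane | C[Al](C)/C=C(\C)CCCCl | intermediate (not isolated)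
9 | (E)-5-chloro-1-iodo-2-methylpent-1-ene | ClCCC/C(C)=C/I | intermediate
10 | (4S,5R,6R,7E)-11-chloro-4-(3,4-dimethoxybenzyloxy)-5-(4-methoxybenzyloxy)-8-methylundeca-1,7-dien-6-ol (germacrane locants: 4E, 6R, 7R, 8S) | ClCCC/C(C)=C/[C@@H](O)[C@@H](OCc1ccc(OC)cc1)[C@@H](OCc1ccc(OC)c(OC)c1)CC=C | intermediate
11 | (4R,5R)-4,5-epoxide of 10, open chain, C6–OH free (4R,5R,6S,7R,8S) | ClCCC[C@@]1(C)O[C@@H]1[C@@H](O)[C@@H](OCc1ccc(OC)cc1)[C@@H](OCc1ccc(OC)c(OC)c1)CC=C | intermediate
12 | C6 TBS ether of 11 (4R,5R,6S,7S,8S) | ClCCC[C@@]1(C)O[C@@H]1[C@@H](O[Si](C)(C)C(C)(C)C)[C@@H](OCc1ccc(OC)cc1)[C@@H](OCc1ccc(OC)c(OC)c1)CC=C | intermediate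
13 | C10 secondary alcohol from hydration of the vinyl group of 12 (C10–OH, C14 methyl; both C10 epimers) | ClCCC[C@@]1(C)O[C@@H]1[C@@H](O[Si](C)(C)C(C)(C)C)[C@@H](OCc1ccc(OC)cc1)[C@@H](OCc1ccc(OC)c(OC)c1)CC(C)O | intermediate
14 | C10 S-acetyl thioester of 13 (both C10 epimers) | ClCCC[C@@]1(C)O[C@@H]1[C@@H](O[Si](C)(C)C(C)(C)C)[C@@H](OCc1ccc(OC)cc1)[C@@H](OCc1ccc(OC)c(OC)c1)CC(C)SC(C)=O | intermediate
15 | cesium C10-thiolate derived from 14 | ClCCC[C@@]1(C)O[C@@H]1[C@@H](O[Si](C)(C)C(C)(C)C)[C@@H](OCc1ccc(OC)cc1)[C@@H](OCc1ccc(OC)c(OC)c1)CC(C)[S-].[Cs+] | intermediate (not isolated)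
16 | eleven-membered cyclic sulfide, S between C1 and C10, with 4R,5R-oxirane, 6S-OTBS, 7S-OPMB, 8S-ODMB, C10 methyl (both C10 epimers) | COc1ccc(CO[C@H]2CC(C)SCCC[C@@]3(C)O[C@@H]3[C@@H](O[Si](C)(C)C(C)(C)C)[C@H]2OCc2ccc(OC)cc2)cc1OC | intermediate
17 | eleven-membered cyclic sulfone (S,S-dioxide of 16), key-step precursor | COc1ccc(CO[C@H]2CC(C)S(=O)(=O)CCC[C@@]3(C)O[C@@H]3[C@@H](O[Si](C)(C)C(C)(C)C)[C@H]2OCc2ccc(OC)cc2)cc1OC | intermediate
18 | 1-bromo derivative of sulfone 17 (Br on C1) | COc1ccc(CO[C@H]2CC(C)S(=O)(=O)C(Br)CC[C@@]3(C)O[C@@H]3[C@@H](O[Si](C)(C)C(C)(C)C)[C@H]2OCc2ccc(OC)cc2)cc1OC | intermediate (not isolated)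
19 | episulfone: thiirane 1,1-dioxide spanning C1 and C10, fused to the ten-membered ring, C2 and C9 trans | COc1ccc(CO[C@H]2CC3(C)C(CC[C@@]4(C)O[C@@H]4[C@@H](O[Si](C)(C)C(C)(C)C)[C@H]2OCc2ccc(OC)cc2)S3(=O)=O)cc1OC | intermediate (not isolated)
20 | ten-membered (1(10)E)-alkene with 4R,5R-oxirane, 6S-OTBS, 7S-OPMB, 8S-ODMB, key-step product | COc1ccc(CO[C@H]2C/C(C)=C/CC[C@@]3(C)O[C@@H]3[C@@H](O[Si](C)(C)C(C)(C)C)[C@H]2OCc2ccc(OC)cc2)cc1OC | intermediate
21 | (1R,4R,5R,6S,7S,8S,10R)-1,10:4,5-diepoxide with C6–OTBS, C7–OPMB, C8–ODMB | COc1ccc(CO[C@H]2C[C@@]3(C)O[C@@H]3CC[C@@]3(C)O[C@@H]3[C@@H](O[Si](C)(C)C(C)(C)C)[C@H]2OCc2ccc(OC)cc2)cc1OC | intermediate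
22 | (1R,4R,5R,6S,7S,8S,10R)-diepoxide with C8–OH, C6–OTBS, C7–OPMB | O[C@H]1C[C@@]2(C)O[C@@H]2CC[C@@]2(C)O[C@@H]2[C@@H](O[Si](C)(C)C(C)(C)C)[C@H]1OCc1ccc(OC)cc1 | intermediate
23 | tiglic acid, (E)-2-methylbut-2-enoic acid | C/C=C(\C)C(=O)O | starting material
24 | tiglic 2,4,6-trichlorobenzoic anhydride | C/C=C(\C)C(=O)OC(=O)c1c(Cl)cc(Cl)cc1Cl | intermediate (not isolated)
25 | C8 tiglate of 22 (C6–OTBS, C7–OPMB) | C/C=C(\C)C(=O)O[C@H]1C[C@@]2(C)O[C@@H]2CC[C@@]2(C)O[C@@H]2[C@@H](O[Si](C)(C)C(C)(C)C)[C@H]1OCc1ccc(OC)cc1 | intermediate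
26 | (1R,4R,5R,6S,7R,8S,10R)-diepoxide with C6–OH, C7–OPMB, C8–O-tigloyl | C/C=C(\C)C(=O)O[C@H]1C[C@@]2(C)O[C@@H]2CC[C@@]2(C)O[C@@H]2[C@@H](O)[C@H]1OCc1ccc(OC)cc1 | intermediate
27 | benzyl 2-(diethoxyphosphoryl)acetate | CCOP(=O)(CC(=O)OCc1ccccc1)OCC | starting material
28 | benzyl 2-(diethoxyphosphoryl)-3-hydroxypropanoate (racemic) | CCOP(=O)(OCC)C(CO)C(=O)OCc1ccccc1 | intermediate
29 | benzyl 3-(tert-butyldimethylsilyloxy)-2-(diethoxyphosphoryl)propanoate (racemic) | CCOP(=O)(OCC)C(CO[Si](C)(C)C(C)(C)C)C(=O)OCc1ccccc1 | intermediate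
30 | 3-(tert-butyldimethylsilyloxy)-2-(diethoxyphosphoryl)propanoic acid (racemic) | CCOP(=O)(OCC)C(CO[Si](C)(C)C(C)(C)C)C(=O)O | intermediate
31 | C6 ester of 26 with acid 30 (C7–OPMB, C8–O-tigloyl, C13–OTBS; both C11 epimers) | C/C=C(\C)C(=O)O[C@H]1C[C@@]2(C)O[C@@H]2CC[C@@]2(C)O[C@@H]2[C@@H](OC(=O)C(CO[Si](C)(C)C(C)(C)C)P(=O)(OCC)OCC)[C@H]1OCc1ccc(OC)cc1 | intermediate
32 | C7 alcohol from 31 (7S; both C11 epimers) | C/C=C(\C)C(=O)O[C@H]1C[C@@]2(C)O[C@@H]2CC[C@@]2(C)O[C@@H]2[C@@H](OC(=O)C(CO[Si](C)(C)C(C)(C)C)P(=O)(OCC)OCC)[C@H]1O | intermediate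
33 | C7 ketone (1R,4R,5R,6R,8S,10R; both C11 epimers) | C/C=C(\C)C(=O)O[C@H]1C[C@@]2(C)O[C@@H]2CC[C@@]2(C)O[C@@H]2[C@@H](OC(=O)C(CO[Si](C)(C)C(C)(C)C)P(=O)(OCC)OCC)C1=O | intermediate
34 | 13-O-TBS ether of the target (1R,4R,5R,6S,8S,10R) | C/C=C(\C)C(=O)O[C@H]1C[C@@]2(C)O[C@@H]2CC[C@@]2(C)O[C@@H]2[C@H]2OC(=O)C(CO[Si](C)(C)C(C)(C)C)=C12 | intermediate
35 | CNP0111480.1: (1R,4R,5R,6S,8S,10R)-1,10:4,5-diepoxy-13-hydroxy-8-tigloyloxygermacr-7(11)-en-12,6-olide | C/C=C(\C)C(=O)O[C@H]1C[C@@]2(C)O[C@@H]2CC[C@@]2(C)O[C@@H]2[C@H]2OC(=O)C(CO)=C12 | target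

Total step count: 26 (22 in the main line, 1 for alkenyl iodide 9, 3 for acid 30).
Longest linear sequence: 22 steps from 2-deoxy-D-ribose (steps 1–5, 7–18 and 22–26).

Steps most likely to fail

1. Step 14. What may go wrong: kinetic closure to the cis-fused episulfone followed by immediate loss of SO2 would deliver the Z-alkene, and repeated bromination at C1 would divert material. The fallback is a two-stage Ramberg–Bäcklund reaction with a preformed halide. It sets out from sulfone 17: deprotonation at the less hindered C1 with LiN(SiMe3)2 in THF at −78 °C and quenching with C2Cl6 should give the 1-chloro sulfone F1, which is isolated. Treatment of F1 with excess KOtBu in THF at −78 °C forms the episulfone cold, where it can be held to epimerise at C1 before being warmed to extrude SO2. The route is rejoined at alkene 20.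

2. Step 12. What may go wrong: intermolecular S-alkylation (oligomer formation) or attack of the thiolate on the oxirane may outrun closure of the eleven-membered ring. The fallback closes the ring with a sulfinate instead of a thiolate. It sets out from thioacetate 14: methanolysis with K2CO3 in MeOH in the presence of methyl acrylate traps the thiolate at once as the sulfide ester F2, and mCPBA oxidises F2 to the sulfone ester F3. One equivalent of NaOMe in MeOH/THF at 0 °C then induces retro-Michael loss of methyl acrylate to give the sodium sulfinate F4, which is not isolated but diluted with DMF containing catalytic NaI and heated to 70 °C. The soft, weakly basic sulfinate, inert towards oxiranes, is S-alkylated at C1 and gives sulfone 17 directly, bypassing 15 and 16.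

3. Step 7. What may go wrong: insufficient facial discrimination in the addition of the alkenylchromium reagent to the α-alkoxy aldehyde, so that much of the 6,7-syn alcohol is formed. The fallback is oxidation followed by chelation-controlled reduction. It sets out from 10 as obtained (both C6 epimers): Dess–Martin oxidation gives the enone F5. 1,2-Reduction with Zn(BH4)2 in Et2O at −30 °C, in which zinc bridges the ketone and the C7 PMB ether and hydride arrives from the less hindered face of the chelate, should return the 6,7-anti alcohol 10.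

Further compounds
F1 | step 14 | 1-chloro derivative of sulfone 17 (Cl on C1) | COc1ccc(CO[C@H]2CC(C)S(=O)(=O)C(Cl)CC[C@@]3(C)O[C@@H]3[C@@H](O[Si](C)(C)C(C)(C)C)[C@H]2OCc2ccc(OC)cc2)cc1OC
F2 | step 12 | open-chain C10 sulfide bearing a 2-(methoxycarbonyl)ethyl group on sulfur | ClCCC[C@@]1(C)O[C@@H]1[C@@H](O[Si](C)(C)C(C)(C)C)[C@@H](OCc1ccc(OC)cc1)[C@@H](OCc1ccc(OC)c(OC)c1)CC(C)SCCC(=O)OC
F3 | step 12 | open-chain C10 sulfone bearing a 2-(methoxycarbonyl)ethyl group on sulfur | ClCCC[C@@]1(C)O[C@@H]1[C@@H](O[Si](C)(C)C(C)(C)C)[C@@H](OCc1ccc(OC)cc1)[C@@H](OCc1ccc(OC)c(OC)c1)CC(C)S(=O)(=O)CCC(=O)OC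
F4 | step 12 | open-chain sodium C10-sulfinate | ClCCC[C@@]1(C)O[C@@H]1[C@@H](O[Si](C)(C)C(C)(C)C)[C@@H](OCc1ccc(OC)cc1)[C@@H](OCc1ccc(OC)c(OC)c1)CC(C)S(=O)[O-].[Na+]
F5 | step 7 | open-chain C6 enone (4E; 7S,8S) | ClCCC/C(C)=C/C(=O)[C@@H](OCc1ccc(OC)cc1)[C@@H](OCc1ccc(OC)c(OC)c1)CC=C
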